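Drimane numbering: ring A is C1–C5/C10 (C4 gem-dimethyl, C10 angular methyl), ring B is C5–C10 (C8 methyl, C9 alkylidene), C11 is the benzylic carbon. Ring B is read as the cyclohexene of a [4+2] cycloaddition whose new bonds, C8–C9 and C5–C10, include the ring-fusion bond, so the precursor is open-chain: a (2E,8E,10E)-trienoyl imide of (4S)-4-benzyloxazolidin-2-one. Its aluminium-promoted intramolecular Diels–Alder reaction closes rings A and B at once; the cis H-5/H-8 relationship across ring B comes from the E,E-diene, the trans fusion from the endo mode, the absolute sense from the auxiliary. The acyl carbon becomes C11; aryllithium addition, dehydration and late sulfation complete the target.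

Key step: step 5

Remark: the two aryl hydrogen sulfates (29, 30) are handled as sodium salts and are listed as the free acids; the last step ends with cold proton exchange to the acid form.
Arene locants: C1' carries C11, C2' and C5' carry the sulfated oxygens, C3' the formyl group, C4' the free hydroxyl, C6' is CH.

Step 1
Reactants: 1 2,2-dimethylpent-4-enal; 2 diethyl [(2E)-but-2-en-1-yl]phosphonate
Product: 3 (5E,7E)-4,4-dimethylnona-1,5,7-triene
Conditions: 2, n-BuLi, THF/DMPU, −78 °C; then 1, −78 °C to rt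
Reagents that add atoms: none
Why: Horner–Wadsworth–Emmons olefination of a non-enolisable, α-quaternary aldehyde with the allylic phosphonate anion (α-attack), which should give the new C5=C6 bond E for steric reasons while the E geometry of the crotyl unit is carried over.

Step 2
Reactants: 3 (5E,7E)-4,4-dimethylnona-1,5,7-triene; 4 ethyl but-2-ynoate
Product: 6 ethyl (2E,8E,10E)-3,7,7-trimethyldodeca-2,8,10-trienoate, via B-alkyl-9-BBN 5 (not isolated)
Conditions: 9-BBN (1.0 equiv), THF, 0 °C to rt; then 4, CuOAc (cat.), P(OPh)3, KOt-Bu (cat.), t-BuOH, 1,4-dioxane, 40 °C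
Reagents that add atoms: none
Why: 9-BBN hydroborates only the monosubstituted terminal alkene (anti-Markovnikov), and copper-catalysed conjugate addition of the B-alkyl group to the ynoate with syn protonation places chain and H cis, that is, chain trans to the ester (2E).

Step 3
Reactants: 6 ethyl (2E,8E,10E)-3,7,7-trimethyldodeca-2,8,10-trienoate
Product: 7 (2E,8E,10E)-3,7,7-trimethyldodeca-2,8,10-trienoic acid
Conditions: LiOH, THF/MeOH/H2O, 40 °C; then 1 M HCl
Reagents that add atoms: lithium hydroxide, [Li+].[OH-]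
Why: saponification by acyl–oxygen cleavage, under which the trisubstituted 2E alkene and the diene should not isomerise.

Step 4
Reactants: 7 (2E,8E,10E)-3,7,7-trimethyldodeca-2,8,10-trienoic acid; 8 (4S)-4-benzyl-1,3-oxazolidin-2-one
Product: 10 (4S)-4-benzyl-3-[(2E,8E,10E)-3,7,7-trimethyldodeca-2,8,10-trienoyl]-1,3-oxazolidin-2-one, via mixed pivalic anhydride 9 (not isolated)
Conditions: PivCl, Et3N, THF, −20 °C; then 8, LiCl, −20 °C to rt
Reagents that add atoms: none
Why: N-acylation of the oxazolidinone through the mixed anhydride, which is attacked at the less hindered enoyl carbonyl; no stereocentre is formed or touched.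

Step 5
Reactants: 10 (4S)-4-benzyl-3-[(2E,8E,10E)-3,7,7-trimethyldodeca-2,8,10-trienoyl]-1,3-oxazolidin-2-one
Product: 11 (4S)-4-benzyl-3-{[(1S,2S,4aS,8aS)-2,5,5,8a-tetramethyl-1,2,4a,5,6,7,8,8a-octahydronaphthalen-1-yl]carbonyl}-1,3-oxazolidin-2-one
Conditions: Me2AlCl (1.6 equiv), CH2Cl2, −30 °C to 0 °C; then 1 M HCl
Reagents that add atoms: none
Why: Excess Me2AlCl turns the imide into a cationic two-point aluminium chelate with an s-cis enoyl group, and this dienophile (C9=C10) adds in a concerted, asynchronous, suprafacial [4+2] fashion to the tethered (E,E)-diene (C5=C6–C7=C8), so that C5–C10 and C8–C9 form together. The closest known reaction type is the Lewis acid-promoted, auxiliary-controlled intramolecular Diels–Alder reaction of N-(2,8,10-trienoyl)oxazolidinones to trans-fused octalins. Ring B closes as the cyclohexene of the cycloaddition, and ring A closes through the same C5–C10 bond as a six-membered ring spanned by C1–C4, with a chair-like tether held exo to the diene (the 1,7,9-decatriene mode). C10 is fixed by attack on the enoyl face anti to the benzyl group of the (4S)-auxiliary (Cα-si face, giving 10S); C5 by the endo position of the chelated carbonyl, which with the E dienophile forces the tether exo and the ring fusion trans; C8 by the E geometry of the C7=C8 propenyl end (CH3-8 on the face of CH3-10); and C9 by the E dienophile geometry (acyl cis to CH3-10, a centre that is removed later). The step needs endo over exo addition and one π-face, and both are secured by the rigid chelate, whose Lewis acid activation strengthens the endo preference and whose benzyl group shields the other face. The gem-dimethyl group at C4 favours the folded reactive conformer and offsets the lower reactivity of the β,β-disubstituted dienophile.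

Step 6
Reactants: 11 (4S)-4-benzyl-3-{[(1S,2S,4aS,8aS)-2,5,5,8a-tetramethyl-1,2,4a,5,6,7,8,8a-octahydronaphthalen-1-yl]carbonyl}-1,3-oxazolidin-2-one
Product: 12 [(1S,2S,4aS,8aS)-2,5,5,8a-tetramethyl-1,2,4a,5,6,7,8,8a-octahydronaphthalen-1-yl]methanol
Conditions: LiAlH4, THF, 0 °C; aqueous NaOH work-up
Reagents that add atoms: none
Why: hydride reduction of the exocyclic imide carbonyl releases the primary alcohol and the intact auxiliary, while the isolated C6=C7 alkene is inert to hydride.

Step 7
Reactants: 12 [(1S,2S,4aS,8aS)-2,5,5,8a-tetramethyl-1,2,4a,5,6,7,8,8a-octahydronaphthalen-1-yl]methanol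
Product: 13 [(1S,2S,4aS,8aS)-2,5,5,8a-tetramethyldecahydronaphthalen-1-yl]methanol
Conditions: H2 (1 atm), PtO2, EtOAc, rt
Reagents that add atoms: none
Why: catalytic hydrogenation of the only alkene (C6=C7), with platinum chosen over palladium to avoid double-bond migration toward C5 or C8 that would scramble those centres; no new stereocentre arises.

Step 8
Reactants: 13 [(1S,2S,4aS,8aS)-2,5,5,8a-tetramethyldecahydronaphthalen-1-yl]methanol
Product: 14 (1S,2S,4aS,8aS)-2,5,5,8a-tetramethyldecahydronaphthalene-1-carbaldehyde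
Conditions: Dess–Martin periodinane, NaHCO3, CH2Cl2, 0 °C to rt
Reagents that add atoms: none
Why: Dess–Martin oxidation under buffered, non-basic conditions, in which the equatorial formyl group at C9 is also the thermodynamic epimer and should hold.

Step 9
Reactants: 15 hydroquinone
Product: 16 1,4-bis(methoxymethoxy)benzene
Conditions: MOMCl, i-Pr2NEt, CH2Cl2, 0 °C to rt
Reagents that add atoms: chloromethyl methyl ether, COCCl
Why: double O-alkylation of the phenols by the oxocarbenium-type electrophile.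

Step 10
Reactants: 16 1,4-bis(methoxymethoxy)benzene
Product: 19 2,5-bis(methoxymethoxy)phenol, via aryllithium 17 (not isolated), via dimethyl arylboronate 18 (not isolated)
Conditions: n-BuLi, THF, 0 °C; B(OMe)3, −78 °C to rt; then 30 % H2O2, 0 °C to rt
Reagents that add atoms: hydrogen peroxide, OO
Why: directed ortho-metalation next to a methoxymethoxy group (all four ring positions are equivalent), borylation and oxidative carbon-to-oxygen 1,2-migration.

Step 11
Reactants: 19 2,5-bis(methoxymethoxy)phenol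
Product: 20 2-hydroxy-3,6-bis(methoxymethoxy)benzaldehyde
Conditions: MgCl2, Et3N, (CH2O)n, MeCN, reflux
Reagents that add atoms: paraformaldehyde (as formaldehyde), C=O
Why: magnesium phenoxide-directed ortho-formylation (hydroxymethylation, then hydride transfer to a second formaldehyde), which can only occur at the single free position ortho to the hydroxyl.

Step 12
Reactants: 20 2-hydroxy-3,6-bis(methoxymethoxy)benzaldehyde
Product: 21 5-bromo-2-hydroxy-3,6-bis(methoxymethoxy)benzaldehyde
Conditions: NBS, MeCN, 0 °C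
Reagents that add atoms: N-bromosuccinimide, O=C1CCC(=O)N1Br
Why: electrophilic aromatic bromination para to the free phenol, the other free position being para to the formyl group and deactivated.

Step 13
Reactants: 21 5-bromo-2-hydroxy-3,6-bis(methoxymethoxy)benzaldehyde
Product: 22 5-bromo-3,6-bis(methoxymethoxy)-2-(prop-2-en-1-yloxy)benzaldehyde
Conditions: allyl bromide, K2CO3, DMF, rt
Reagents that add atoms: allyl bromide, C=CCBr
Why: Williamson etherification, which gives the C4' oxygen a group that is orthogonal to the acetals and removable at the end without acid.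

Step 14
Reactants: 22 5-bromo-3,6-bis(methoxymethoxy)-2-(prop-2-en-1-yloxy)benzaldehyde; 14 (1S,2S,4aS,8aS)-2,5,5,8a-tetramethyldecahydronaphthalene-1-carbaldehyde
Product: 25 5-{hydroxy[(1S,2S,4aS,8aS)-2,5,5,8a-tetramethyldecahydronaphthalen-1-yl]methyl}-3,6-bis(methoxymethoxy)-2-(prop-2-en-1-yloxy)benzaldehyde (both carbinol epimers), via lithium α-amino alkoxide 23 (not isolated), via aryllithium 24 (not isolated)
Conditions: lithium 4-methylpiperazin-1-ide (from 1-methylpiperazine, n-BuLi), THF, −78 °C; t-BuLi (2 equiv), −78 °C; then 14, −78 to −20 °C; then H2O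
Reagents that add atoms: none
Why: the formyl group is masked in situ as its α-amino alkoxide, bromine–lithium exchange gives the aryllithium, and its 1,2-addition to the hindered aldehyde forms C11 as an epimer mixture that does not matter because the centre is eliminated in the next step.

Step 15
Reactants: 25 5-{hydroxy[(1S,2S,4aS,8aS)-2,5,5,8a-tetramethyldecahydronaphthalen-1-yl]methyl}-3,6-bis(methoxymethoxy)-2-(prop-2-en-1-yloxy)benzaldehyde
Product: 27 3,6-bis(methoxymethoxy)-2-(prop-2-en-1-yloxy)-5-{(E)-[(2S,4aS,8aS)-2,5,5,8a-tetramethyloctahydronaphthalen-1(2H)-ylidene]methyl}benzaldehyde, via benzylic mesylate 26 (not isolated)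
Conditions: MsCl, Et3N, DMAP (cat.), CH2Cl2, 0 °C to 40 °C
Reagents that add atoms: none
Why: the mesylate of the electron-rich benzylic alcohol ionises and loses H-9 (E1), so both carbinol epimers should converge on the E alkene, in which the aryl group faces C8–H and not the quaternary C10 (A1,3 strain control).

Step 16
Reactants: 27 3,6-bis(methoxymethoxy)-2-(prop-2-en-1-yloxy)-5-{(E)-[(2S,4aS,8aS)-2,5,5,8a-tetramethyloctahydronaphthalen-1(2H)-ylidene]methyl}benzaldehyde
Product: 28 3,6-dihydroxy-2-(prop-2-en-1-yloxy)-5-{(E)-[(2S,4aS,8aS)-2,5,5,8a-tetramethyloctahydronaphthalen-1(2H)-ylidene]methyl}benzaldehyde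
Conditions: HCl (1.25 M in MeOH), THF, 0 °C to rt; aq. NaHCO3
Reagents that add atoms: none
Why: mild acid-catalysed acetal exchange removes both methoxymethyl groups as dimethoxymethane far faster than the allyl ether or the hindered styrene can react.

Step 17
Reactants: 28 3,6-dihydroxy-2-(prop-2-en-1-yloxy)-5-{(E)-[(2S,4aS,8aS)-2,5,5,8a-tetramethyloctahydronaphthalen-1(2H)-ylidene]methyl}benzaldehyde
Product: 29 3-formyl-2-(prop-2-en-1-yloxy)-5-{(E)-[(2S,4aS,8aS)-2,5,5,8a-tetramethyloctahydronaphthalen-1(2H)-ylidene]methyl}-1,4-phenylene bis(hydrogen sulfate)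
Conditions: SO3·pyridine (excess), pyridine, 50 °C, argon; then aq. NaHCO3
Reagents that add atoms: sulfur trioxide–pyridine complex, [O-]S(=O)(=O)[n+]1ccccc1
Why: O-sulfation of the two free phenols by the SO3 donor, with the C4' oxygen blocked as its allyl ether so that only the C2' and C5' oxygens are sulfated.

Step 18
Reactants: 29 3-formyl-2-(prop-2-en-1-yloxy)-5-{(E)-[(2S,4aS,8aS)-2,5,5,8a-tetramethyloctahydronaphthalen-1(2H)-ylidene]methyl}-1,4-phenylene bis(hydrogen sulfate)
Product: 30 3-formyl-2-hydroxy-5-{(E)-[(2S,4aS,8aS)-2,5,5,8a-tetramethyloctahydronaphthalen-1(2H)-ylidene]methyl}-1,4-phenylene bis(hydrogen sulfate)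
Conditions: Pd(PPh3)4 (cat.), morpholine, THF/MeOH, rt; then Dowex 50WX8 (H+ form), H2O, 0 °C, freeze-drying
Reagents that add atoms: none
Why: Tsuji–Trost-type deallylation, in which zerovalent palladium ionises the aryl allyl ether to a π-allyl complex that morpholine traps, leaving sulfate esters, aldehyde and styrene untouched before cold proton exchange gives the free acid.

Compound list
1 | 2,2-dimethylpent-4-enal | C=CCC(C)(C)C=O | starting material
2 | diethyl [(2E)-but-2-en-1-yl]phosphonate | C/C=C/CP(=O)(OCC)OCC | starting material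
3 | (5E,7E)-4,4-dimethylnona-1,5,7-triene | C=CCC(C)(C)/C=C/C=C/C | intermediate
4 | ethyl but-2-ynoate | CC#CC(=O)OCC | starting material
5 | 9-[(5E,7E)-4,4-dimethylnona-5,7-dien-1-yl]-9-borabicyclo[3.3.1]nonane | C/C=C/C=C/C(C)(C)CCCB1C2CCCC1CCC2 | intermediate
6 | ethyl (2E,8E,10E)-3,7,7-trimethyldodeca-2,8,10-trienoate | CCOC(=O)/C=C(C)/CCCC(C)(C)/C=C/C=C/C | intermediate
7 | (2E,8E,10E)-3,7,7-trimethyldodeca-2,8,10-trienoic acid | OC(=O)/C=C(C)/CCCC(C)(C)/C=C/C=C/C | intermediate
8 | (4S)-4-benzyl-1,3-oxazolidin-2-one | O=C1N[C@@H](Cc2ccccc2)CO1 | starting material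
9 | 2,2-dimethylpropanoic (2E,8E,10E)-3,7,7-trimethyldodeca-2,8,10-trienoic anhydride | CC(C)(C)C(=O)OC(=O)/C=C(C)/CCCC(C)(C)/C=C/C=C/C | intermediate
10 | (4S)-4-benzyl-3-[(2E,8E,10E)-3,7,7-trimethyldodeca-2,8,10-trienoyl]-1,3-oxazolidin-2-one | C/C=C/C=C/C(C)(C)CCC/C(C)=C/C(=O)N1[C@@H](Cc2ccccc2)COC1=O | intermediate
11 | (4S)-4-benzyl-3-{[(1S,2S,4aS,8aS)-2,5,5,8a-tetramethyl-1,2,4a,5,6,7,8,8a-octahydronaphthalen-1-yl]carbonyl}-1,3-oxazolidin-2-one (trans-fused octalin, C6=C7, 5α-H, 8β-CH3, 9β-acyl, 10β-CH3) | C[C@H]1C=C[C@H]2C(C)(C)CCC[C@]2(C)[C@H]1C(=O)N1[C@@H](Cc2ccccc2)COC1=O | intermediate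
12 | [(1S,2S,4aS,8aS)-2,5,5,8a-tetramethyl-1,2,4a,5,6,7,8,8a-octahydronaphthalen-1-yl]methanol | C[C@H]1C=C[C@H]2C(C)(C)CCC[C@]2(C)[C@H]1CO | intermediate
13 | [(1S,2S,4aS,8aS)-2,5,5,8a-tetramethyldecahydronaphthalen-1-yl]methanol | C[C@H]1CC[C@H]2C(C)(C)CCC[C@]2(C)[C@H]1CO | intermediate
14 | (1S,2S,4aS,8aS)-2,5,5,8a-tetramethyldecahydronaphthalene-1-carbaldehyde | C[C@H]1CC[C@H]2C(C)(C)CCC[C@]2(C)[C@H]1C=O | intermediate
15 | hydroquinone | Oc1ccc(O)cc1 | starting material
16 | 1,4-bis(methoxymethoxy)benzene | COCOc1ccc(OCOC)cc1 | intermediate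
17 | [2,5-bis(methoxymethoxy)phenyl]lithium | [Li]c1cc(OCOC)ccc1OCOC | intermediate
18 | dimethyl [2,5-bis(methoxymethoxy)phenyl]boronate | COB(OC)c1cc(OCOC)ccc1OCOC | intermediate
19 | 2,5-bis(methoxymethoxy)phenol | Oc1cc(OCOC)ccc1OCOC | intermediate
20 | 2-hydroxy-3,6-bis(methoxymethoxy)benzaldehyde | O=Cc1c(O)c(OCOC)ccc1OCOC | intermediate
21 | 5-bromo-2-hydroxy-3,6-bis(methoxymethoxy)benzaldehyde | O=Cc1c(O)c(OCOC)cc(Br)c1OCOC | intermediate
22 | 5-bromo-3,6-bis(methoxymethoxy)-2-(prop-2-en-1-yloxy)benzaldehyde | O=Cc1c(OCC=C)c(OCOC)cc(Br)c1OCOC | intermediate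
23 | lithium [5-bromo-3,6-bis(methoxymethoxy)-2-(prop-2-en-1-yloxy)phenyl](4-methylpiperazin-1-yl)methanolate | [Li]OC(N1CCN(C)CC1)c1c(OCC=C)c(OCOC)cc(Br)c1OCOC | intermediate
24 | the aryllithium from 23 (lithium in place of bromine) | [Li]OC(N1CCN(C)CC1)c1c(OCC=C)c(OCOC)cc([Li])c1OCOC | intermediate
25 | 5-{hydroxy[(1S,2S,4aS,8aS)-2,5,5,8a-tetramethyldecahydronaphthalen-1-yl]methyl}-3,6-bis(methoxymethoxy)-2-(prop-2-en-1-yloxy)benzaldehyde (epimers at the carbinol carbon) | C[C@H]1CC[C@H]2C(C)(C)CCC[C@]2(C)[C@H]1C(O)c1cc(OCOC)c(OCC=C)c(C=O)c1OCOC | intermediate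
26 | methanesulfonate of 25 | C[C@H]1CC[C@H]2C(C)(C)CCC[C@]2(C)[C@H]1C(OS(C)(=O)=O)c1cc(OCOC)c(OCC=C)c(C=O)c1OCOC | intermediate
27 | 3,6-bis(methoxymethoxy)-2-(prop-2-en-1-yloxy)-5-{(E)-[(2S,4aS,8aS)-2,5,5,8a-tetramethyloctahydronaphthalen-1(2H)-ylidene]methyl}benzaldehyde | C[C@H]1CC[C@H]2C(C)(C)CCC[C@]2(C)/C1=C/c1cc(OCOC)c(OCC=C)c(C=O)c1OCOC | intermediate
28 | 3,6-dihydroxy-2-(prop-2-en-1-yloxy)-5-{(E)-[(2S,4aS,8aS)-2,5,5,8a-tetramethyloctahydronaphthalen-1(2H)-ylidene]methyl}benzaldehyde | C[C@H]1CC[C@H]2C(C)(C)CCC[C@]2(C)/C1=C/c1cc(O)c(OCC=C)c(C=O)c1O | intermediate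
29 | 3-formyl-2-(prop-2-en-1-yloxy)-5-{(E)-[(2S,4aS,8aS)-2,5,5,8a-tetramethyloctahydronaphthalen-1(2H)-ylidene]methyl}-1,4-phenylene bis(hydrogen sulfate) | C[C@H]1CC[C@H]2C(C)(C)CCC[C@]2(C)/C1=C/c1cc(OS(=O)(=O)O)c(OCC=C)c(C=O)c1OS(=O)(=O)O | intermediate
30 | 3-formyl-2-hydroxy-5-{(E)-[(2S,4aS,8aS)-2,5,5,8a-tetramethyloctahydronaphthalen-1(2H)-ylidene]methyl}-1,4-phenylene bis(hydrogen sulfate) | C[C@H]1CC[C@H]2C(C)(C)CCC[C@]2(C)/C1=C/c1cc(OS(=O)(=O)O)c(O)c(C=O)c1OS(=O)(=O)O | target

Total step count: 18. Longest linear sequence: 13 (steps 1–8, then 14–18); the arene branch (steps 9–13) joins at step 14.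

Steps most likely to fail

Step 5. The β,β-disubstituted enoyl imide may react too slowly with the chelating Lewis acid, and the higher temperature then needed may erode endo and facial control or let the diene isomerise. The fallback replaces auxiliary control by catalyst control on the more reactive enal. It sets out from 6, which i-Bu2AlH (CH2Cl2, −78 °C) reduces to (2E,8E,10E)-3,7,7-trimethyldodeca-2,8,10-trien-1-ol F1, and MnO2 oxidises this to (2E,8E,10E)-3,7,7-trimethyldodeca-2,8,10-trienal F2. F2 is cyclised with a chiral N-protonated oxazaborolidine (from α,α-diphenylprolinol and o-tolylboronic acid, activated with Tf2NH, CH2Cl2, −78 to −20 °C). The facial sense on this β,β-disubstituted enal is not predicted here, so the prolinol enantiomer that furnishes the 10S series is chosen after a first run with either antipode. The product is (1S,2S,4aS,8aS)-2,5,5,8a-tetramethyl-1,2,4a,5,6,7,8,8a-octahydronaphthalene-1-carbaldehyde F3, and hydrogenation of C6=C7 (H2, RhCl(PPh3)3, benzene) comes back to the route at 14.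

Step 14. The basic aryllithium may enolise the hindered aldehyde 14, the exchange may be incomplete beside the in situ protected formyl group, or t-BuLi may attack the allyl ether, all of which lower conversion. The fallback uses an isolated acetal and a less basic organocerium reagent. It sets out from 22, which HC(OMe)3 and pyridinium p-toluenesulfonate in MeOH convert into 1-bromo-3-(dimethoxymethyl)-2,5-bis(methoxymethoxy)-4-(prop-2-en-1-yloxy)benzene F4. Bromine–lithium exchange (n-BuLi, THF, −78 °C), transmetalation with anhydrous CeCl3 and addition to 14 give [3-(dimethoxymethyl)-2,5-bis(methoxymethoxy)-4-(prop-2-en-1-yloxy)phenyl][(1S,2S,4aS,8aS)-2,5,5,8a-tetramethyldecahydronaphthalen-1-yl]methanol F5. Brief treatment with pyridinium p-toluenesulfonate in wet acetone unmasks the formyl group and comes back to the route at 25.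

Step 17. Sulfation of the hindered, hydrogen-bonded C2' hydroxyl may stay incomplete, and prolonged heating may let the hydroquinone oxidise in air. The fallback uses protected sulfate diesters. It sets out from 28, which 2,2,2-trichloroethyl chlorosulfate, Et3N and DMAP in THF at 0 °C convert into 3-formyl-2-(prop-2-en-1-yloxy)-5-{(E)-[(2S,4aS,8aS)-2,5,5,8a-tetramethyloctahydronaphthalen-1(2H)-ylidene]methyl}-1,4-phenylene bis(2,2,2-trichloroethyl) bis(sulfate) F6. Reductive removal of the trichloroethyl groups with Zn dust and HCO2NH4 in MeOH comes back to the route at 29 (as its ammonium salt).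

Further compounds
F1 | step 5 | (2E,8E,10E)-3,7,7-trimethyldodeca-2,8,10-trien-1-ol | OC/C=C(C)/CCCC(C)(C)/C=C/C=C/C
F2 | step 5 | (2E,8E,10E)-3,7,7-trimethyldodeca-2,8,10-trienal | O=C/C=C(C)/CCCC(C)(C)/C=C/C=C/C
F3 | step 5 | (1S,2S,4aS,8aS)-2,5,5,8a-tetramethyl-1,2,4a,5,6,7,8,8a-octahydronaphthalene-1-carbaldehyde | C[C@H]1C=C[C@H]2C(C)(C)CCC[C@]2(C)[C@H]1C=O
F4 | step 14 | 1-bromo-3-(dimethoxymethyl)-2,5-bis(methoxymethoxy)-4-(prop-2-en-1-yloxy)benzene | COC(OC)c1c(OCC=C)c(OCOC)cc(Br)c1OCOC
F5 | step 14 | [3-(dimethoxymethyl)-2,5-bis(methoxymethoxy)-4-(prop-2-en-1-yloxy)phenyl][(1S,2S,4aS,8aS)-2,5,5,8a-tetramethyldecahydronaphthalen-1-yl]methanol | C[C@H]1CC[C@H]2C(C)(C)CCC[C@]2(C)[C@H]1C(O)c1cc(OCOC)c(OCC=C)c(C(OC)OC)c1OCOC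
F6 | step 17 | 3-formyl-2-(prop-2-en-1-yloxy)-5-{(E)-[(2S,4aS,8aS)-2,5,5,8a-tetramethyloctahydronaphthalen-1(2H)-ylidene]methyl}-1,4-phenylene bis(2,2,2-trichloroethyl) bis(sulfate) | C[C@H]1CC[C@H]2C(C)(C)CCC[C@]2(C)/C1=C/c1cc(OS(=O)(=O)OCC(Cl)(Cl)Cl)c(OCC=C)c(C=O)c1OS(=O)(=O)OCC(Cl)(Cl)Cl
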